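The numbers in the tables are calculated from invented constants, noise included.

**The count.** Two percentages and one choice are asked of us, and we reach them by counting places rather than by integrating rate laws.

| flask | starting complex | incoming ligand | leaving ligand | remark | time |
|---|---|---|---|---|---|
| cedar | 0.0014 M | 2.4 mM | 1 mM | run made earlier |  |
| elm | 0.0023 M | 2.4 mM | 1 mM | run made earlier |  |
| west | 0.0030 M | 2.40 mM | 1.00 mM |  | 25 min |
| south | 0.0020 M | 2.40 mM | 1.00 mM |  | 15 min |

| run | time / min | complex with two exchanged / % | starting complex / % |
|---|---|---|---|
| cedar | 0.833 | 5.1 | 44.4 |
| cedar | 2.00 | 15.3 | 23.7 |
| cedar | 5.00 | 31.4 | 14.3 |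
| cedar | 10.0 | 43.5 | 14.2 |
| elm | 2.50 | 12.0 | 31.5 |
| elm | 5.00 | 17.0 | 29.3 |
| elm | 8.00 | 21.6 | 30.8 |
| elm | 10.0 | 24.7 | 31.8 |

(readings scatter by 0.5 percentage points)

- which of the two ends with the higher amount of complex with two exchanged, in percent of the starting complex charged ("neither" if they lie within 2 percentage points) (west / south / neither)
- complex with two exchanged at the end, in percent of the starting complex charged, west
- complex with two exchanged at the end, in percent of the starting complex charged, south

- steps that have been proposed: starting complex + incoming ligand <-> leaving ligand + complex with one exchanged; complex with one exchanged + incoming ligand <-> leaving ligand + complex with two exchanged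

**The budget.** Each complex has two places to exchange, and the readings let us count how many have been used: in the elm run at 10.0 min, the incoming ligand taken up comes to 89.0% of its charge. South offers 4.00 mM of places to 2.40 mM of incoming ligand, fewer ligands than places, so incoming ligand is the limiting reagent.

**The zero.** Let f be the filling, the charge of incoming ligand divided by the places: 60.0% in south, 40.0% in west. If the whole charge of incoming ligand were taken up and the second place filled as readily as the first, the places would fill independently, and a complex would hold both with probability f squared. In south this statistical share s is 36.0%, the amount of complex with two exchanged that the charge gives by counting, and in west it is 16.0%.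

**The runs.** The elm run has s = 27.2% and read 24.7% at 10.0 min, a little lower and still rising from 21.6%. The cedar run, with s = 73.5%, read 43.5% at that time, so s is a mark on the scale and no clock. We commit to about s for each flask, which puts south higher than west.

**The forecast.** The forecast also names south, at 34% against 24% for west, higher than our west, on the ground that “the larger charge lowers west's percentage”.

**The flask.** South ends at 32.2% and west at 19.4%, so south ends higher. Read at 150 min, south stands at 35.8%, and read at 250 min, west stands at 20.6%. Against s, south stands 3.8 percentage points under its 36.0% at the asked time, and west stands 3.4 points over its 16.0%.

    starting complex + incoming ligand ⇌ leaving ligand + complex with one exchanged (K = 14.0, k = 9.00 /M/s)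
    complex with one exchanged + incoming ligand ⇌ leaving ligand + complex with two exchanged (K = 12.0, k = 1.90 /M/s)

**A neighbour.** A neighbour of south charged with 0.0034 M of starting complex has s = 12.5%. Computed at 15.0 min, that neighbour holds 14.2% of complex with two exchanged.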